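**Retrosynthetic overview**
1. Target ⇒ acid 17 + (R)-glycidyl PMB ether 18: the carboxylate opens the epoxide at its terminal carbon, then acetylation and PMB removal.
2. Side chain: the C5–CH2 bond comes from coupling the C5 enol triflate 13 (from ketone 12) with the homoprenyl Grignard reagent.
3. Key step: ring B, the C4a–C5 bond and the C4a quaternary centre come from an electrochemical cobalt-hydride HAT cyclisation of alkene-nitrile 10.
4. C1 and C8a are set on ring A by anti-selective vinyl conjugate addition and enolate alkylation of enone 4; the vinyl group becomes the ester.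
5. Ring A (with C2) is bought as (R)-pulegone; ring order is A (chiral pool) then B (electrochemical cyclisation).

Assumption: (R)-glycidyl 4-methoxybenzyl ether 18 (the PMB ether of (S)-glycidol) is taken as a catalogue compound; C1–C8a below are the naphthalene locants of the acyl part of the target.

**Step 1**
Reactants: 1 (R)-pulegone
Product: 2 (5R)-1,5-dimethyl-2-(propan-2-ylidene)cyclohexan-1-ol (C1 epimers)
Conditions: MeLi, CeCl3, THF, −78 °C
Reagents that add atoms: methyllithium, [Li]C
Why: Organocerium 1,2-addition to the hindered, easily enolised enone; the new carbinol centre is destroyed in step 3 and the pulegone stereocentre (future C2) is untouched.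

**Step 2**
Reactants: 2 (5R)-1,5-dimethyl-2-(propan-2-ylidene)cyclohexan-1-ol
Product: 3 (4R)-2-hydroxy-2,4-dimethylcyclohexan-1-one (C2 epimers)
Conditions: O3, CH2Cl2/MeOH, NaHCO3, −78 °C; then Me2S
Reagents that add atoms: ozone, [O-][O+]=O
Why: Ozonolysis with reductive work-up cleaves the electron-rich tetrasubstituted alkene to the ring ketone and acetone, moving the carbonyl to the future C4a.

**Step 3**
Reactants: 3 (4R)-2-hydroxy-2,4-dimethylcyclohexan-1-one
Product: 4 (4R)-2,4-dimethylcyclohex-2-en-1-one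
Conditions: SOCl2, pyridine, CH2Cl2, 0 °C → rt
Reagents that add atoms: none
Why: Chlorosulfite E2 dehydration of a tertiary α-ketol gives the conjugated endocyclic enone (the reaction type used for 17α-hydroxy-20-keto steroids); the γ-stereocentre is not touched.

**Step 4**
Reactants: 4 (4R)-2,4-dimethylcyclohex-2-en-1-one; 5 4-iodobutanenitrile
Product: 8 4-[(1R,2S,3R)-2-ethenyl-1,3-dimethyl-6-oxocyclohexyl]butanenitrile, via silyl enol ether 6 (not isolated), via lithium enolate 7 (not isolated)
Conditions: CH2=CHMgBr, CuBr·SMe2 (10 mol %), TMSCl, THF, −78 °C; volatiles removed; MeLi, THF, 0 °C; 5, HMPA, −40 °C → rt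
Reagents that add atoms: vinylmagnesium bromide, C=C[Mg]Br
Why: Tandem conjugate addition–enolate alkylation: the vinyl copper reagent adds anti to the C2 methyl (sets C1), and the regiodefined lithium enolate is alkylated anti to the new vinyl group (sets quaternary C8a).

**Step 5**
Reactants: 8 4-[(1R,2S,3R)-2-ethenyl-1,3-dimethyl-6-oxocyclohexyl]butanenitrile
Product: 9 methyl (1S,2R,6R)-2-(3-cyanopropyl)-2,6-dimethyl-3-oxocyclohexane-1-carboxylate
Conditions: O3, NaOH (2.5 M in MeOH), CH2Cl2, −78 °C
Reagents that add atoms: ozone, [O-][O+]=O; methanol, CO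
Why: Marshall ozonolysis in basic methanol turns the terminal alkene directly into the methyl ester; ketone and nitrile are inert, and C1 keeps its trans (thermodynamically preferred) configuration.

**Step 6**
Reactants: 9 methyl (1S,2R,6R)-2-(3-cyanopropyl)-2,6-dimethyl-3-oxocyclohexane-1-carboxylate
Product: 10 methyl (1S,2R,6R)-2-(3-cyanopropyl)-2,6-dimethyl-3-methylidenecyclohexane-1-carboxylate
Conditions: Zn, CH2Br2, TiCl4, THF/CH2Cl2, 0 °C → rt
Reagents that add atoms: dibromomethane, BrCBr
Why: Takai–Lombardo methylenation is non-basic, works on α-quaternary ketones and leaves the ester and nitrile alone.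

**Step 7**
Reactants: 10 methyl (1S,2R,6R)-2-(3-cyanopropyl)-2,6-dimethyl-3-methylidenecyclohexane-1-carboxylate
Product: 12 methyl (1S,2R,4aS,8aR)-2,4a,8a-trimethyl-5-oxodecahydronaphthalene-1-carboxylate, via ketimine 11 (not isolated)
Conditions: Co(salen) [N,N'-bis(salicylidene)ethylenediaminocobalt, C16H14CoN2O2] (10 mol %), Et3NHBF4 (3 equiv), n-Bu4NBF4, MeCN, undivided cell, Zn anode, Ni-foam cathode, constant current, 2.5 F/mol, rt; then 1 M HCl, THF
Reagents that add atoms: water, O
Why: Proposed new method: cathodic reduction of the divalent cobalt salen complex and protonation give a trivalent cobalt hydride that transfers H• to the exocyclic CH2 (which becomes the C4a methyl); the tertiary C4a radical adds 6-exo-dig to the nitrile on the tether from C8a, so the ring closes cis and C4a–Me ends cis to C8a–Me; the iminyl radical is reduced and protonated to ketimine 11, which is hydrolysed on work-up; closest known reaction types are the Fe(acac)3/PhSiH3 HAT-initiated alkene–nitrile radical cyclisation and cobalt-electrocatalytic HAT isomerisation/hydrofunctionalisation of alkenes.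

**Step 8**
Reactants: 12 methyl (1S,2R,4aS,8aR)-2,4a,8a-trimethyl-5-oxodecahydronaphthalene-1-carboxylate
Product: 13 methyl (1S,2R,4aS,8aR)-2,4a,8a-trimethyl-5-{[(trifluoromethyl)sulfonyl]oxy}-1,2,3,4,4a,7,8,8a-octahydronaphthalene-1-carboxylate
Conditions: KN(SiMe3)2, PhNTf2, THF, −78 °C
Reagents that add atoms: N-phenylbis(trifluoromethanesulfonimide), O=S(=O)(N(c1ccccc1)S(=O)(=O)C(F)(F)F)C(F)(F)F
Why: Enol triflate formation; the ketone can enolise only towards C6 because C4a is quaternary, and the hindered tertiary C1–H of the ester is not removed.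

**Step 9**
Reactants: 13 enol triflate (name as in step 8); 14 5-bromo-2-methylpent-2-ene
Product: 16 methyl (1S,2R,4aR,8aR)-2,4a,8a-trimethyl-5-(4-methylpent-3-en-1-yl)-1,2,3,4,4a,7,8,8a-octahydronaphthalene-1-carboxylate, via Grignard reagent 15 (not isolated)
Conditions: 14, Mg, THF, rt; then 13, Fe(acac)3 (5 mol %), THF/NMP, −30 °C
Reagents that add atoms: none
Why: Iron-catalysed Kumada-type (Fürstner) coupling of an alkenyl triflate with an alkyl Grignard reagent is fast at −30 °C, spares the hindered ester and fixes the C5=C6 position.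

**Step 10**
Reactants: 16 methyl ester (name as in step 9)
Product: 17 (1S,2R,4aR,8aR)-2,4a,8a-trimethyl-5-(4-methylpent-3-en-1-yl)-1,2,3,4,4a,7,8,8a-octahydronaphthalene-1-carboxylic acid
Conditions: n-PrSLi, HMPA, rt; then 1 M HCl
Reagents that add atoms: none
Why: SN2 O-demethylation by thiolate cleaves the hindered methyl ester at the methyl carbon, so neither C1 nor the alkenes are affected.

**Step 11**
Reactants: 17 acid (name as in step 10); 18 (2R)-2-{[(4-methoxyphenyl)methoxy]methyl}oxirane
Product: 20 (2S)-2-(acetyloxy)-3-[(4-methoxyphenyl)methoxy]propyl (1S,2R,4aR,8aR)-2,4a,8a-trimethyl-5-(4-methylpent-3-en-1-yl)-1,2,3,4,4a,7,8,8a-octahydronaphthalene-1-carboxylate, via hydroxy ester 19 (not isolated)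
Conditions: Cs2CO3 (10 mol %), DMF, 80 °C; then Ac2O, Et3N, DMAP (cat.), 0 °C → rt
Reagents that add atoms: acetic anhydride, CC(=O)OC(C)=O
Why: The carboxylate opens the epoxide by SN2 at the terminal CH2, so the purchased glycerol stereocentre is untouched and the hindered acid needs no activation; DMAP-catalysed acetylation then caps the secondary hydroxyl.

**Step 12**
Reactants: 20 PMB ether acetate (name as in step 11)
Product: 21 (2S)-2-(acetyloxy)-3-hydroxypropyl (1S,2R,4aR,8aR)-2,4a,8a-trimethyl-5-(4-methylpent-3-en-1-yl)-1,2,3,4,4a,7,8,8a-octahydronaphthalene-1-carboxylate (target)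
Conditions: DDQ, CH2Cl2/pH 7 phosphate buffer (10:1), 0 °C
Reagents that add atoms: none
Why: Oxidative PMB ether cleavage under buffered neutral conditions frees the primary alcohol without acetyl migration and is much faster than any reaction of the trisubstituted alkenes.

**Compound list**
1 | (R)-pulegone, (5R)-5-methyl-2-(propan-2-ylidene)cyclohexan-1-one | C[C@@H]1CCC(=C(C)C)C(=O)C1 | starting material
2 | (5R)-1,5-dimethyl-2-(propan-2-ylidene)cyclohexan-1-ol (C1 epimers) | C[C@@H]1CCC(=C(C)C)C(C)(O)C1 | intermediate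
3 | (4R)-2-hydroxy-2,4-dimethylcyclohexan-1-one (C2 epimers) | C[C@@H]1CCC(=O)C(C)(O)C1 | intermediate
4 | (4R)-2,4-dimethylcyclohex-2-en-1-one | C[C@@H]1CCC(=O)C(C)=C1 | intermediate
5 | 4-iodobutanenitrile | N#CCCCI | starting material
6 | {[(3S,4R)-3-ethenyl-2,4-dimethylcyclohex-1-en-1-yl]oxy}trimethylsilane | C=C[C@H]1[C@H](C)CCC(O[Si](C)(C)C)=C1C | intermediate (not isolated)
7 | lithium (3S,4R)-3-ethenyl-2,4-dimethylcyclohex-1-en-1-olate | C=C[C@H]1[C@H](C)CCC(O[Li])=C1C | intermediate (not isolated)
8 | 4-[(1R,2S,3R)-2-ethenyl-1,3-dimethyl-6-oxocyclohexyl]butanenitrile | C=C[C@H]1[C@H](C)CCC(=O)[C@]1(C)CCCC#N | intermediate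
9 | methyl (1S,2R,6R)-2-(3-cyanopropyl)-2,6-dimethyl-3-oxocyclohexane-1-carboxylate | COC(=O)[C@H]1[C@H](C)CCC(=O)[C@]1(C)CCCC#N | intermediate
10 | methyl (1S,2R,6R)-2-(3-cyanopropyl)-2,6-dimethyl-3-methylidenecyclohexane-1-carboxylate | COC(=O)[C@H]1[C@H](C)CCC(=C)[C@]1(C)CCCC#N | intermediate
11 | methyl (1S,2R,4aS,8aR)-5-imino-2,4a,8a-trimethyldecahydronaphthalene-1-carboxylate | COC(=O)[C@H]1[C@H](C)CC[C@]2(C)C(=N)CCC[C@]12C | intermediate (not isolated)
12 | methyl (1S,2R,4aS,8aR)-2,4a,8a-trimethyl-5-oxodecahydronaphthalene-1-carboxylate | COC(=O)[C@H]1[C@H](C)CC[C@]2(C)C(=O)CCC[C@]12C | intermediate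
13 | methyl (1S,2R,4aS,8aR)-2,4a,8a-trimethyl-5-{[(trifluoromethyl)sulfonyl]oxy}-1,2,3,4,4a,7,8,8a-octahydronaphthalene-1-carboxylate | COC(=O)[C@H]1[C@H](C)CC[C@]2(C)C(OS(=O)(=O)C(F)(F)F)=CCC[C@]12C | intermediate
14 | 5-bromo-2-methylpent-2-ene | CC(C)=CCCBr | starting material
15 | (4-methylpent-3-en-1-yl)magnesium bromide | CC(C)=CCC[Mg]Br | intermediate (not isolated)
16 | methyl (1S,2R,4aR,8aR)-2,4a,8a-trimethyl-5-(4-methylpent-3-en-1-yl)-1,2,3,4,4a,7,8,8a-octahydronaphthalene-1-carboxylate | COC(=O)[C@H]1[C@H](C)CC[C@]2(C)C(CCC=C(C)C)=CCC[C@]12C | intermediate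
17 | (1S,2R,4aR,8aR)-2,4a,8a-trimethyl-5-(4-methylpent-3-en-1-yl)-1,2,3,4,4a,7,8,8a-octahydronaphthalene-1-carboxylic acid | OC(=O)[C@H]1[C@H](C)CC[C@]2(C)C(CCC=C(C)C)=CCC[C@]12C | intermediate
18 | (2R)-2-{[(4-methoxyphenyl)methoxy]methyl}oxirane | COc1ccc(COC[C@H]2CO2)cc1 | starting material
19 | (2S)-2-hydroxy-3-[(4-methoxyphenyl)methoxy]propyl (1S,2R,4aR,8aR)-2,4a,8a-trimethyl-5-(4-methylpent-3-en-1-yl)-1,2,3,4,4a,7,8,8a-octahydronaphthalene-1-carboxylate | COc1ccc(COC[C@H](O)COC(=O)[C@H]2[C@H](C)CC[C@]3(C)C(CCC=C(C)C)=CCC[C@]23C)cc1 | intermediate (not isolated)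
20 | (2S)-2-(acetyloxy)-3-[(4-methoxyphenyl)methoxy]propyl (1S,2R,4aR,8aR)-2,4a,8a-trimethyl-5-(4-methylpent-3-en-1-yl)-1,2,3,4,4a,7,8,8a-octahydronaphthalene-1-carboxylate | COc1ccc(COC[C@H](OC(C)=O)COC(=O)[C@H]2[C@H](C)CC[C@]3(C)C(CCC=C(C)C)=CCC[C@]23C)cc1 | intermediate
21 | (2S)-2-(acetyloxy)-3-hydroxypropyl (1S,2R,4aR,8aR)-2,4a,8a-trimethyl-5-(4-methylpent-3-en-1-yl)-1,2,3,4,4a,7,8,8a-octahydronaphthalene-1-carboxylate | CC(=O)O[C@@H](CO)COC(=O)[C@H]1[C@H](C)CC[C@]2(C)C(CCC=C(C)C)=CCC[C@]12C | target

**Step count:** 12 steps in total; longest linear sequence 12 steps (1 → 21).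

**Steps most likely to fail**

Step 7 (the proposed new step). The tertiary radical may be hydrogenated before it closes onto the nitrile, or the cobalt hydride may only evolve hydrogen. The fallback sets out from ketone 9 and uses known chemistry only. MeMgBr/CeCl3 (THF, −78 °C) adds to the ketone ahead of the ester and nitrile to give methyl (1S,2R,6R)-2-(3-cyanopropyl)-3-hydroxy-2,3,6-trimethylcyclohexane-1-carboxylate F1. Methyl chlorooxoacetate with pyridine and DMAP converts it into methyl (1S,2R,6R)-2-(3-cyanopropyl)-3-[(methoxyoxalyl)oxy]-2,3,6-trimethylcyclohexane-1-carboxylate F2. Bu3SnH and AIBN in refluxing toluene (slow addition) fragment the tertiary oxalate to the same C4a radical, which cyclises onto the nitrile as in known tin-mediated nitrile cyclisations. Acidic work-up of ketimine 11 brings the route back at ketone 12.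

Step 4. The copper-catalysed addition may give too little of the anti (C1/C2 trans) isomer, and the hindered enolate may alkylate poorly with a primary iodide. The fallback sets out from enone 4 and changes the order of bond formation. A visible-light Giese addition of the methoxycarbonyl radical (methyl N-phthalimidoyl oxalate, Ru(bpy)3(PF6)2, Hantzsch ester, blue LEDs; a known reaction) anti to the C2 methyl gives methyl (1S,6R)-2,6-dimethyl-3-oxocyclohexane-1-carboxylate F3. Its more substituted, thermodynamic enolate (NaH, DME, 60 °C) is then alkylated with 5 anti to the ester group. This comes back to the route at keto ester 9 and bypasses 8 and step 5.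

Step 3. The tertiary α-ketol may give chloride, the exocyclic methylene isomer or α-ketol rearrangement instead of clean dehydration. The fallback sets out from 3. SmI2 (THF/MeOH, −78 °C) removes the α-hydroxyl to give (4R)-2,4-dimethylcyclohexan-1-one F4. TMSCl, Et3N in DMF at 100 °C gives the more substituted silyl enol ether, trimethyl{[(4R)-2,4-dimethylcyclohex-1-en-1-yl]oxy}silane F5. Saegusa–Ito oxidation with Pd(OAc)2 in MeCN then returns to the route at enone 4.

**Further compounds**
F1 | step 7 | methyl (1S,2R,6R)-2-(3-cyanopropyl)-3-hydroxy-2,3,6-trimethylcyclohexane-1-carboxylate | COC(=O)[C@H]1[C@H](C)CCC(C)(O)[C@]1(C)CCCC#N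
F2 | step 7 | methyl (1S,2R,6R)-2-(3-cyanopropyl)-3-[(methoxyoxalyl)oxy]-2,3,6-trimethylcyclohexane-1-carboxylate | COC(=O)[C@H]1[C@H](C)CCC(C)(OC(=O)C(=O)OC)[C@]1(C)CCCC#N
F3 | step 4 | methyl (1S,6R)-2,6-dimethyl-3-oxocyclohexane-1-carboxylate | COC(=O)[C@H]1[C@H](C)CCC(=O)C1C
F4 | step 3 | (4R)-2,4-dimethylcyclohexan-1-one | C[C@@H]1CCC(=O)C(C)C1
F5 | step 3 | trimethyl{[(4R)-2,4-dimethylcyclohex-1-en-1-yl]oxy}silane | C[C@@H]1CCC(O[Si](C)(C)C)=C(C)C1
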